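## The problem

The target 27 is numbered as follows: lactone carbonyl C1, ring alkene C2=C3, C4, N–CH C5, C6 to C8, spiro carbon C9, C10 to C12, ring CH C13, CHMe C14, cis alkene C15=C16, carbinol C17, alkene C18=C19 with chlorine on C19, C20, OCH2 C21, NCH2 C22. A cyclopentane (C9–C13) is spiro-fused at C9 to a piperidine (N, C5–C9). The nitrogen is shared with a tetrahydropyridine (N, C22, C2, C3, C4, C5) that carries the C1 carboxyl, and a 15-membered lactone runs from C1 through O–C21 back to C14. Four of the five stereocentres (C5, C9, C13, C14) are grouped around the spiro centre; C17 sits alone in the macrocycle. C13 and C14 have to be made together. C13 can then direct the fully substituted, nitrogen-bearing C9 (the new carbon arm enters trans to the C14 side chain), and C9 with C13 can direct C5 through a chair piperidine. Nothing in the core reaches C17, which needs reagent control. The C17 carbinol is doubly allylic and next to a chloroalkene, so it ionises with acid. It, the Z alkene, the vinyl chloride (C17 and C20 cis) and the lactone must appear late, and the β-amino enoate of ring C tolerates neither strong base nor hydride. The opening for the key step is that C5 and C6 lie between the nitrogen and the arm C8–C7–C6 on C9. An amine on C9 whose arm ends in a vinylsilane can be condensed with a three-carbon aldehyde (C5–C3) and the piperidine closed by a C5–C6 bond from the imine.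

## Retrosynthesis

**C1–O bond (27 to 26).** The lactone is opened at the ester bond to the dihydroxy acid 26. Closing the ring at C16–C17 or at C15=C16 would place a stereocentre or an alkene geometry under macrocyclic control; the ester bond has no stereochemical consequence. 26 comes from 25 by one hydrolysis that removes the methyl ester and the C21 acetate together. The forward step must acylate the primary C21 hydroxyl in preference to the hindered C17 hydroxyl.

**C16–C17 bond and the cis alkene (25 to 24 to 20 + 23).** The Z alkene is taken back to the alkyne 24, and 24 is cut between C16 and C17 into the core alkyne 20 and the chloro enal 23. A Wittig cut at C15=C16 would need an ylide with a β-oxygen, and a vinyl-metal addition would need strong base beside the ester. The cut separates all four core stereocentres from a five-carbon fragment. The forward addition must be a 1,2-addition with catalyst-controlled facial selectivity, and the semihydrogenation must spare the vinyl chloride.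

**Fragment 23 (to 22 to 21).** C17 is removed as carbon monoxide, leaving vinyl iodide 22. The C–I and C–Cl bonds are cut back to but-3-yn-1-yl acetate 21. Anti addition of ICl puts chlorine trans to the future C17. Hydrochlorination of an ynal or ynoate would give the opposite geometry.

**C15–C16 homologation (20 to 19 to 18 to 17).** The alkyne carbon C16 is removed to aldehyde 19, which comes from alcohol 18 and silyl ether 17. The silyl ether lets C15 pass through the core assembly as a protected alcohol.

**Ring C: C2=C3 and N–C22 (17 to 15 to 13 + 14).** The enoate alkene is cut as an intramolecular Horner–Wadsworth–Emmons reaction of aldehyde 16, and N–C22 as a conjugate addition of amine 13 to phosphonoacrylate 14. A plain ester aldol would need strong base next to a β-amino aldehyde, and a Mannich closure would leave a C3 ketone to remove. The forward steps need a hindered secondary amine to add to an unhindered CH2 terminus, and the olefination to outrun retro-Michael loss of the amine.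

**Saturation and debenzylation (13 to 12).** The C6=C7 alkene and the benzyl ether of 12 are removed in one hydrogenation.

**C5–C6 bond, the key cut (12 to 11 to 9 + 10).** The piperidine is opened between C5 and C6 to imine 11, made from amine 9 and 3-(benzyloxy)propanal 10. Cutting N–C5 (aza-Michael) would need a C5–C3 enoate chain built linearly on C9. Cutting C8–C9 would need a chiral allylsilane amine. Here C3–C5 arrive as a commercial aldehyde. The forward reaction must be a 6-endo closure that sets C5 relative to C9. For that the silyl group is placed Z, so that it is axial and aligned with the developing cation in the chair that keeps the C4 chain equatorial.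

**C8–C9 bond (9 to 8 to 7 to 5 + 6).** The amine is a reduced nitro group, and the nitro group allows C9 to be quaternised through its nitronate. The Z vinylsilane comes from silylalkyne 7, made from nitro compound 5 and propargyl bromide 6. A π-allylpalladium route would give the E vinylsilane, the less suitable isomer for the closure. The forward alkylation must be a C-alkylation anti to the C13 side chain.

**C13–C14 bond (5 to 4 to 3 to 1 + 2).** Both stereocentres come from one enamine-catalysed Michael addition of propanal 2 to 1-nitrocyclopent-1-ene 1, followed by reduction and silylation.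

## Roads not taken

**Alternative 1:** Hidden symmetry. The cut is C9–C13: the achiral nitro dienoate A1 would close by an intramolecular nitronate Michael addition under a chiral amine–thiourea catalyst to the nitrocyclopentane A2. One catalytic step would set the quaternary C9 and C13 and tell two identical arms apart. The remaining arm already carries the C5–C3 enoate for a thermodynamically controlled aza-Michael piperidine closure. In both respects it is more convergent than the chosen plan. Its weak points are structural. A secondary nitronate must add to an unactivated enoate to form a quaternary centre, the nitro group must end cis to the new side chain, and A2 lacks the C14 methyl group. The methyl would have to be added by enolate alkylation next to C13 under acyclic control, in the presence of a second methyl ester that must be told apart. The chosen plan sets C13 and C14, methyl included, in its first step, and pays for that with a separate quaternisation of C9.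

**Alternative 2:** Carbonylative macrolactonization. The cut is C1–C2 and C1–O: the enol triflate A3 with a free C21 hydroxyl would give the C17 silyl ether A4 of the target under Pd(PPh3)4 and carbon monoxide. It avoids the amino acid seco compound and carboxyl activation, and the enoate need not survive the side-chain steps; there it is better than the chosen ending. It concerns only the endgame and still needs a synthesis of the azaspiro core. The enol triflate must be formed regioselectively from an α-amino ketone (toward C3, not C22). The acylpalladium must be captured by a remote alcohol at high dilution in the presence of a tertiary amine and a vinyl chloride. The chosen plan relies instead on a carbodiimide lactonization, whose main open question is site selectivity, and on an enoate made without a ketone intermediate.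

**Alternative 3:** Aza-Michael and formaldehyde Mannich double annulation. The cuts are N–C5, N–C22 and C22–C2: the amino enone A5 would give the tricyclic β-keto ester A6 in one pot. It forms two rings at once, and C5 is set by a reversible conjugate addition, which is more secure than the kinetic chair control of the chosen key step. Against it, A5 contains a primary amine beside a polymerisable vinylogous β-keto ester and must be unmasked in the flask. A6 also carries a C3 ketone that has to be reduced and eliminated to reach the C2=C3 enoate. The chosen plan builds the piperidine from two simple fragments, reaches the enoate directly at the right oxidation level, and keeps the reversible aza-Michael closure as its fallback.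

Key step: step 7

Remark on the chemistry: 1-nitrocyclopent-1-ene 1 is taken as purchasable.
Remark on the chemistry: in step 16 the ProPhenol antipode is defined by the face it must attack (Re face of the aldehyde of 23), not by a ligand descriptor.

## Route

Step 1
Reactants: 1 1-nitrocyclopent-1-ene; 2 propanal
Product: 4 (2R)-2-[(1R)-2-nitrocyclopentyl]propan-1-ol (both epimers at the nitro carbon), via nitro aldehyde 3 (not isolated)
Conditions: (S)-α,α-diphenylprolinol trimethylsilyl ether (20 mol%), PhCO2H (20 mol%), 2 (3 equiv), toluene, 0 °C → rt; then NaBH4, MeOH, 0 °C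
Reagents that add atoms: none
Why: Enamine-catalysed Michael addition of an aldehyde to a nitroalkene; the E enamine, shielded on one face by the diarylmethyl group, adds in a synclinal arrangement in which the ring CH2 (C12) plays the part of the β-substituent trans to NO2, which should give the syn C13/C14 pair (13R,14R). Reduction in the same flask protects the α-centre C14 from epimerisation; the nitro-bearing carbon is left as a mixture because it is planarised in step 3.

Step 2
Reactants: 4 nitro alcohol
Product: 5 tert-butyl{(2R)-2-[(1R)-2-nitrocyclopentyl]propoxy}diphenylsilane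
Conditions: TBDPSCl, imidazole, DMF, rt
Reagents that add atoms: tert-butyl(chloro)diphenylsilane, CC(C)(C)[Si](Cl)(c1ccccc1)c1ccccc1
Why: Standard silylation of a primary alcohol; the diphenyl silyl ether is chosen over a dimethyl one because it must survive acetic acid in step 5 and CF3CO2H in step 7.

Step 3
Reactants: 5 nitro silyl ether; 6 3-bromo-1-(trimethylsilyl)prop-1-yne
Product: 7 tert-butyl{(2R)-2-[(1R,2S)-2-nitro-2-[3-(trimethylsilyl)prop-2-yn-1-yl]cyclopentyl]propoxy}diphenylsilane
Conditions: CuBr (10 mol%), N,N′-diaryl β-diketimine ligand (12 mol%), NaOtBu, 1,4-dioxane, 60 °C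
Reagents that add atoms: none
Why: Copper-catalysed C-propargylation of a secondary nitroalkane (thermal redox pathway through the copper nitronate and a propargyl radical) forms the tertiary nitro centre where plain alkylation would go on oxygen. The new C8–C9 bond should form on the nitronate face anti to the C13 side chain, which puts nitrogen cis to that chain (9S).

Step 4
Reactants: 7 silylalkyne
Product: 8 tert-butyl{(2R)-2-[(1R,2S)-2-nitro-2-[(2Z)-3-(trimethylsilyl)prop-2-en-1-yl]cyclopentyl]propoxy}diphenylsilane
Conditions: H2 (1 atm), Pd/CaCO3 poisoned with Pb(OAc)2, quinoline, hexane–EtOAc, rt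
Reagents that add atoms: none
Why: Lindlar semihydrogenation delivers both hydrogens to one face of the silylalkyne and gives the Z vinylsilane; a tertiary aliphatic nitro group is not reduced under these conditions.

Step 5
Reactants: 8 Z-vinylsilane nitro compound
Product: 9 (1S,2R)-2-[(2R)-1-{[tert-butyl(diphenyl)silyl]oxy}propan-2-yl]-1-[(2Z)-3-(trimethylsilyl)prop-2-en-1-yl]cyclopentan-1-amine
Conditions: Zn dust, AcOH, THF, rt
Reagents that add atoms: none
Why: Zinc reduction of a tertiary nitro group to the primary amine; the vinylsilane and the silyl ether are inert to zinc in acetic acid, and C9 carries no hydrogen that could epimerise.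

Step 6
Reactants: 9 amine; 10 3-(benzyloxy)propanal
Product: 11 (1E)-3-(benzyloxy)-N-{(1S,2R)-2-[(2R)-1-{[tert-butyl(diphenyl)silyl]oxy}propan-2-yl]-1-[(2Z)-3-(trimethylsilyl)prop-2-en-1-yl]cyclopentyl}propan-1-imine
Conditions: MgSO4, CH2Cl2, rt; filtered, concentrated and used crude
Reagents that add atoms: none
Why: Condensation of a primary amine with an aldehyde under dehydration; a tert-alkyl aldimine is hindered enough to resist aldol-type self-condensation and has no hydrogen on C9 toward which it could tautomerise.

Step 7
Reactants: 11 imine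
Product: 12 (1R,5S,7S)-7-[2-(benzyloxy)ethyl]-1-[(2R)-1-{[tert-butyl(diphenyl)silyl]oxy}propan-2-yl]-6-azaspiro[4.5]dec-8-ene
Conditions: CF3CO2H (1.2 equiv), MeCN, 0 → 60 °C; then aq NaHCO3
Reagents that add atoms: none
Why: Proposed new method: protonation of the tert-alkyl aldimine gives an N–H iminium ion whose carbon C5 is attacked by the silicon-bearing vinyl carbon C6 in a 6-endo closure of the piperidine, and the β-silyl cation at C7 loses Me3Si to leave the C6=C7 alkene. The closest known reaction type is the acid- or InCl3-promoted iminium–vinylsilane (aza-silyl-Prins) cyclization of N-alkyl (Z)-4-silylbut-3-enylamines with aldehydes to 1,2,5,6-tetrahydropyridines; a preformed imine of a primary amine on a quaternary carbon has not been shown in it. Silicon fixes the regiochemistry (C6 attacks, not C7) and the position of the alkene. In the chair transition state the E iminium places the C4 chain equatorial and the Z silyl group axial, parallel to the empty orbital developing at C7, which is why the Z isomer was built. C5 is set relative to C9 by the chair that also keeps the larger C13 branch of the cyclopentane equatorial, so the C4 chain and C13 end up cis on the piperidine (5S in 12). A 2-azonia-Cope shift to a cyclopentylidene iminium ion with an allylsilane is a likely competing path; it would re-form C8–C9 anti to the C13 side chain through the same chair and should converge on the same diastereomer. Geminal substitution at C9 favours closure, and one equivalent of CF3CO2H in MeCN should leave the diphenyl silyl ether and the benzyl ether intact.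

Step 8
Reactants: 12 tetrahydropyridine
Product: 13 2-[(1R,5S,7R)-1-[(2R)-1-{[tert-butyl(diphenyl)silyl]oxy}propan-2-yl]-6-azaspiro[4.5]decan-7-yl]ethan-1-ol
Conditions: H2 (1 atm), Pd(OH)2/C, AcOH (2 equiv), EtOH, rt
Reagents that add atoms: none
Why: Catalytic hydrogenation saturates the cis ring alkene and hydrogenolyses the benzyl ether; acetic acid protonates the amine, which would otherwise inhibit the debenzylation. No stereocentre is touched (the C5 descriptor changes only because the ligand priorities change).

Step 9
Reactants: 13 amino alcohol; 14 methyl 2-(dimethoxyphosphoryl)prop-2-enoate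
Product: 15 methyl 3-[(1R,5S,7R)-1-[(2R)-1-{[tert-butyl(diphenyl)silyl]oxy}propan-2-yl]-7-(2-hydroxyethyl)-6-azaspiro[4.5]decan-6-yl]-2-(dimethoxyphosphoryl)propanoate (both epimers at the phosphonate carbon)
Conditions: 14 (1.5 equiv), MeOH, rt
Reagents that add atoms: none
Why: Aza-Michael addition of a secondary amine to a doubly activated acrylate; the acceptor terminus is an unsubstituted CH2, the least demanding electrophile for this hindered nitrogen, and the neutral alcohol does not compete without base.

Step 10
Reactants: 15 phosphonate alcohol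
Product: 17 methyl (1S,2R,9a'R)-2-[(2R)-1-{[tert-butyl(diphenyl)silyl]oxy}propan-2-yl]-1',4',7',8',9',9a'-hexahydrospiro[cyclopentane-1,6'-quinolizine]-3'-carboxylate, via β-amino aldehyde 16 (not isolated)
Conditions: SO3·pyridine, DMSO, iPr2NEt, CH2Cl2, 0 °C; then LiCl, DBU, MeCN, 0 °C → rt
Reagents that add atoms: none
Why: Parikh–Doering oxidation tolerates the tertiary amine, and the intramolecular Horner–Wadsworth–Emmons reaction under Masamune–Roush conditions closes the six-membered ring C at C2=C3; the ring allows only one alkene geometry. The β-amino aldehyde is not isolated because it can lose the amine by retro-Michael reaction.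

Step 11
Reactants: 17 tricyclic silyl ether
Product: 18 methyl (1S,2R,9a'R)-2-[(2R)-1-hydroxypropan-2-yl]-1',4',7',8',9',9a'-hexahydrospiro[cyclopentane-1,6'-quinolizine]-3'-carboxylate
Conditions: Bu4NF, AcOH, THF, rt
Reagents that add atoms: none
Why: Fluoride cleavage of the silyl ether; buffering with acetic acid keeps the medium from becoming basic enough to affect the enoate.

Step 12
Reactants: 18 primary alcohol
Product: 19 methyl (1S,2R,9a'R)-2-[(2R)-1-oxopropan-2-yl]-1',4',7',8',9',9a'-hexahydrospiro[cyclopentane-1,6'-quinolizine]-3'-carboxylate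
Conditions: SO3·pyridine, DMSO, iPr2NEt, CH2Cl2, 0 °C
Reagents that add atoms: none
Why: Parikh–Doering oxidation to the aldehyde at low temperature; the α-centre C14 should survive if the aldehyde is used at once.

Step 13
Reactants: 19 aldehyde
Product: 20 methyl (1S,2R,9a'R)-2-[(2R)-but-3-yn-2-yl]-1',4',7',8',9',9a'-hexahydrospiro[cyclopentane-1,6'-quinolizine]-3'-carboxylate
Conditions: dimethyl (1-diazo-2-oxopropyl)phosphonate, K2CO3, MeOH, 0 °C → rt
Reagents that add atoms: dimethyl (1-diazo-2-oxopropyl)phosphonate, COP(=O)(OC)C(=[N+]=[N-])C(C)=O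
Why: Ohira–Bestmann homologation turns the aldehyde into the terminal alkyne (C16 added) under carbonate in methanol, which matches the methyl ester and is mild enough for an α-branched aldehyde.

Step 14
Reactants: 21 but-3-yn-1-yl acetate
Product: 22 (3E)-3-chloro-4-iodobut-3-en-1-yl acetate
Conditions: ICl, CH2Cl2, −78 → 0 °C
Reagents that add atoms: iodine monochloride, ClI
Why: Electrophilic iodochlorination of a terminal alkyne: iodine adds to the terminal carbon and chloride opens the iodonium ion at the internal carbon from the opposite face, so I and Cl are trans and the future C17 will be cis to C20.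

Step 15
Reactants: 22 vinyl iodide
Product: 23 (3E)-3-chloro-5-oxopent-3-en-1-yl acetate
Conditions: CO (1 atm), Pd(PPh3)4 (5 mol%), Bu3SnH (slow addition), THF, 50 °C
Reagents that add atoms: carbon monoxide, [C-]#[O+]
Why: Palladium-catalysed reductive carbonylation (formylation) of a vinyl iodide: zerovalent palladium inserts into C–I and not C–Cl, CO insertion and hydride transfer from tin give the enal with retention of alkene geometry. The tin hydride is kept limiting so that the activated C–Cl of the product is not reduced; the enal is used without storage.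

Step 16
Reactants: 20 core alkyne; 23 chloro enal
Product: 24 methyl (1S,2R,9a'R)-2-[(2R,5S,6E)-9-(acetyloxy)-7-chloro-5-hydroxynon-6-en-3-yn-2-yl]-1',4',7',8',9',9a'-hexahydrospiro[cyclopentane-1,6'-quinolizine]-3'-carboxylate
Conditions: Me2Zn (3 equiv), ProPhenol (20 mol%, antipode for Re-face addition), Ph3P=O (40 mol%), 23 (2 equiv), toluene, 0 °C → rt; then aq NH4Cl
Reagents that add atoms: none
Why: Zinc–ProPhenol-catalysed alkynylation of an α,β-unsaturated aldehyde: the methylzinc acetylide of 20 adds 1,2 inside the dinuclear zinc pocket, which selects the aldehyde face and sets C17 independently of the remote core. Both esters are inert to the organozinc; Re-face attack gives the spatial arrangement of the target (S by descriptor while C16 is alkynyl).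

Step 17
Reactants: 24 propargylic alcohol
Product: 25 methyl (1S,2R,9a'R)-2-[(2S,3Z,5R,6E)-9-(acetyloxy)-7-chloro-5-hydroxynona-3,6-dien-2-yl]-1',4',7',8',9',9a'-hexahydrospiro[cyclopentane-1,6'-quinolizine]-3'-carboxylate
Conditions: H2 (1 atm), Pd/CaCO3 poisoned with Pb(OAc)2, quinoline, EtOAc, rt
Reagents that add atoms: none
Why: Lindlar semihydrogenation gives the cis C15=C16 alkene; the trisubstituted enoate and the vinyl chloride are much slower to reduce on the poisoned catalyst.

Step 18
Reactants: 25 diene diester
Product: 26 (1S,2R,9a'R)-2-[(2S,3Z,5R,6E)-7-chloro-5,9-dihydroxynona-3,6-dien-2-yl]-1',4',7',8',9',9a'-hexahydrospiro[cyclopentane-1,6'-quinolizine]-3'-carboxylic acid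
Conditions: LiOH, THF–MeOH–H2O, 0 °C → rt; then pH 7 buffer
Reagents that add atoms: lithium hydroxide, [Li+].[OH-]
Why: Saponification cleaves the methyl ester and the C21 acetate in one operation; the vinyl chloride is no longer conjugated to a carbonyl, and the doubly allylic alcohol is stable to base.

Step 19
Reactants: 26 seco acid
Product: 27 target macrolactone (5R,9S,13R,14S,17R; 15Z,18E in the locants defined above)
Conditions: EDC·HCl, DMAP, DMAP·HCl, CHCl3, reflux, slow addition of 26 (final concentration about 1 mM)
Reagents that add atoms: none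
Why: Keck macrolactonization through the acylpyridinium ion; the primary C21 hydroxyl should be acylated in preference to the hindered, doubly allylic C17 hydroxyl, whose acylation would also need a strained 11-membered ring. The proton source suppresses N-acylurea formation.

## Compound list

1 | 1-nitrocyclopent-1-ene | O=[N+]([O-])C1=CCCC1 | starting material
2 | propanal | CCC=O | starting material
3 | (2R)-2-[(1R)-2-nitrocyclopentyl]propanal (epimers at the nitro carbon) | O=C[C@H](C)[C@H]1CCCC1[N+](=O)[O-] | intermediate
4 | (2R)-2-[(1R)-2-nitrocyclopentyl]propan-1-ol (epimers at the nitro carbon) | OC[C@H](C)[C@H]1CCCC1[N+](=O)[O-] | intermediate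
5 | tert-butyl{(2R)-2-[(1R)-2-nitrocyclopentyl]propoxy}diphenylsilane | CC(C)(C)[Si](c1ccccc1)(c1ccccc1)OC[C@H](C)[C@H]1CCCC1[N+](=O)[O-] | intermediate
6 | 3-bromo-1-(trimethylsilyl)prop-1-yne | C[Si](C)(C)C#CCBr | starting material
7 | tert-butyl{(2R)-2-[(1R,2S)-2-nitro-2-[3-(trimethylsilyl)prop-2-yn-1-yl]cyclopentyl]propoxy}diphenylsilane | CC(C)(C)[Si](c1ccccc1)(c1ccccc1)OC[C@H](C)[C@H]1CCC[C@@]1(CC#C[Si](C)(C)C)[N+](=O)[O-] | intermediate
8 | tert-butyl{(2R)-2-[(1R,2S)-2-nitro-2-[(2Z)-3-(trimethylsilyl)prop-2-en-1-yl]cyclopentyl]propoxy}diphenylsilane | CC(C)(C)[Si](c1ccccc1)(c1ccccc1)OC[C@H](C)[C@H]1CCC[C@@]1(C/C=C\[Si](C)(C)C)[N+](=O)[O-] | intermediate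
9 | (1S,2R)-2-[(2R)-1-{[tert-butyl(diphenyl)silyl]oxy}propan-2-yl]-1-[(2Z)-3-(trimethylsilyl)prop-2-en-1-yl]cyclopentan-1-amine | CC(C)(C)[Si](c1ccccc1)(c1ccccc1)OC[C@H](C)[C@H]1CCC[C@]1(N)C/C=C\[Si](C)(C)C | intermediate
10 | 3-(benzyloxy)propanal | O=CCCOCc1ccccc1 | starting material
11 | (1E)-3-(benzyloxy)-N-{(1S,2R)-2-[(2R)-1-{[tert-butyl(diphenyl)silyl]oxy}propan-2-yl]-1-[(2Z)-3-(trimethylsilyl)prop-2-en-1-yl]cyclopentyl}propan-1-imine | CC(C)(C)[Si](c1ccccc1)(c1ccccc1)OC[C@H](C)[C@H]1CCC[C@]1(/N=C/CCOCc1ccccc1)C/C=C\[Si](C)(C)C | intermediate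
12 | (1R,5S,7S)-7-[2-(benzyloxy)ethyl]-1-[(2R)-1-{[tert-butyl(diphenyl)silyl]oxy}propan-2-yl]-6-azaspiro[4.5]dec-8-ene | CC(C)(C)[Si](c1ccccc1)(c1ccccc1)OC[C@H](C)[C@H]1CCC[C@]12CC=C[C@H](CCOCc1ccccc1)N2 | intermediate
13 | 2-[(1R,5S,7R)-1-[(2R)-1-{[tert-butyl(diphenyl)silyl]oxy}propan-2-yl]-6-azaspiro[4.5]decan-7-yl]ethan-1-ol | CC(C)(C)[Si](c1ccccc1)(c1ccccc1)OC[C@H](C)[C@H]1CCC[C@]12CCC[C@H](CCO)N2 | intermediate
14 | methyl 2-(dimethoxyphosphoryl)prop-2-enoate | C=C(C(=O)OC)P(=O)(OC)OC | starting material
15 | methyl 3-[(1R,5S,7R)-1-[(2R)-1-{[tert-butyl(diphenyl)silyl]oxy}propan-2-yl]-7-(2-hydroxyethyl)-6-azaspiro[4.5]decan-6-yl]-2-(dimethoxyphosphoryl)propanoate | CC(C)(C)[Si](c1ccccc1)(c1ccccc1)OC[C@H](C)[C@H]1CCC[C@]12CCC[C@H](CCO)N2CC(C(=O)OC)P(=O)(OC)OC | intermediate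
16 | methyl 3-[(1R,5S,7R)-1-[(2R)-1-{[tert-butyl(diphenyl)silyl]oxy}propan-2-yl]-7-(2-oxoethyl)-6-azaspiro[4.5]decan-6-yl]-2-(dimethoxyphosphoryl)propanoate | CC(C)(C)[Si](c1ccccc1)(c1ccccc1)OC[C@H](C)[C@H]1CCC[C@]12CCC[C@H](CC=O)N2CC(C(=O)OC)P(=O)(OC)OC | intermediate
17 | methyl (1S,2R,9a'R)-2-[(2R)-1-{[tert-butyl(diphenyl)silyl]oxy}propan-2-yl]-1',4',7',8',9',9a'-hexahydrospiro[cyclopentane-1,6'-quinolizine]-3'-carboxylate | COC(=O)C1=CC[C@H]2CCC[C@]3(CCC[C@@H]3[C@@H](C)CO[Si](c3ccccc3)(c3ccccc3)C(C)(C)C)N2C1 | intermediate
18 | methyl (1S,2R,9a'R)-2-[(2R)-1-hydroxypropan-2-yl]-1',4',7',8',9',9a'-hexahydrospiro[cyclopentane-1,6'-quinolizine]-3'-carboxylate | COC(=O)C1=CC[C@H]2CCC[C@]3(CCC[C@@H]3[C@@H](C)CO)N2C1 | intermediate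
19 | methyl (1S,2R,9a'R)-2-[(2R)-1-oxopropan-2-yl]-1',4',7',8',9',9a'-hexahydrospiro[cyclopentane-1,6'-quinolizine]-3'-carboxylate | COC(=O)C1=CC[C@H]2CCC[C@]3(CCC[C@@H]3[C@@H](C)C=O)N2C1 | intermediate
20 | methyl (1S,2R,9a'R)-2-[(2R)-but-3-yn-2-yl]-1',4',7',8',9',9a'-hexahydrospiro[cyclopentane-1,6'-quinolizine]-3'-carboxylate | COC(=O)C1=CC[C@H]2CCC[C@]3(CCC[C@@H]3[C@@H](C)C#C)N2C1 | intermediate
21 | but-3-yn-1-yl acetate | CC(=O)OCCC#C | starting material
22 | (3E)-3-chloro-4-iodobut-3-en-1-yl acetate | I/C=C(/Cl)CCOC(C)=O | intermediate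
23 | (3E)-3-chloro-5-oxopent-3-en-1-yl acetate | O=C/C=C(/Cl)CCOC(C)=O | intermediate
24 | methyl (1S,2R,9a'R)-2-[(2R,5S,6E)-9-(acetyloxy)-7-chloro-5-hydroxynon-6-en-3-yn-2-yl]-1',4',7',8',9',9a'-hexahydrospiro[cyclopentane-1,6'-quinolizine]-3'-carboxylate | COC(=O)C1=CC[C@H]2CCC[C@]3(CCC[C@@H]3[C@@H](C)C#C[C@@H](O)/C=C(/Cl)CCOC(C)=O)N2C1 | intermediate
25 | methyl (1S,2R,9a'R)-2-[(2S,3Z,5R,6E)-9-(acetyloxy)-7-chloro-5-hydroxynona-3,6-dien-2-yl]-1',4',7',8',9',9a'-hexahydrospiro[cyclopentane-1,6'-quinolizine]-3'-carboxylate | COC(=O)C1=CC[C@H]2CCC[C@]3(CCC[C@@H]3[C@@H](C)/C=C\[C@@H](O)/C=C(/Cl)CCOC(C)=O)N2C1 | intermediate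
26 | (1S,2R,9a'R)-2-[(2S,3Z,5R,6E)-7-chloro-5,9-dihydroxynona-3,6-dien-2-yl]-1',4',7',8',9',9a'-hexahydrospiro[cyclopentane-1,6'-quinolizine]-3'-carboxylic acid | OC(=O)C1=CC[C@H]2CCC[C@]3(CCC[C@@H]3[C@@H](C)/C=C\[C@@H](O)/C=C(/Cl)CCO)N2C1 | intermediate
27 | target: 15-membered lactone of 26 between C1 and O–C21 (5R,9S,13R,14S,17R; 15Z,18E) | C[C@H]1/C=C\[C@@H](O)/C=C(/Cl)CCOC(=O)C2=CC[C@H]3CCC[C@]4(CCC[C@H]14)N3C2 | target

## Step count and least certain steps

Total: 19 steps. Longest linear sequence: 17 steps (steps 1–13 and 16–19). The chloro enal 23 takes two further steps (14 and 15).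

**Step 7 (key step).** The closure may be slow for an N–H iminium ion on a quaternary carbon, so that hydrolysis or protodesilylation competes. The 2-azonia-Cope pathway also breaks and re-forms the C8–C9 bond, so the relative configuration of C5 and C9 could leak if the chairs are not well differentiated. The fallback gives up the C5–C6 cut for a reversible aza-Michael closure and sets out from 5. Tsuji–Trost allylation of its nitronate with allyl methyl carbonate and Pd(PPh3)4 gives the allyl nitro compound F1. Hydroboration with 9-BBN and Suzuki–Miyaura coupling with methyl (Z)-3-iodoacrylate (Pd(dppf)Cl2, AsPh3, Cs2CO3) gives the nitro enoate F2. Zinc in acetic acid frees the amine, which adds to the enoate under thermodynamic control to give the piperidine ester F3 with the C4 chain and C13 equatorial. LiAlH4 reduction of the ester rejoins the route at 13.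

**Step 1.** The trisubstituted cyclic nitroalkene may react sluggishly with the hindered enamine, and the syn selectivity may erode. The fallback sets out from 2 and forms the ring after the Michael addition. (E)-5-Chloro-1-nitropent-1-ene F4 (Henry reaction of 4-chlorobutanal with nitromethane, then dehydration) is a β-monosubstituted nitroalkene, the best-behaved class for this catalysis. Addition of 2 under the same catalyst and NaBH4 reduction give the chloro nitro alcohol F5, and silylation gives its silyl ether F6. NaI and DBU then close the cyclopentane by 5-exo-tet C-alkylation of the nitronate, and the route is rejoined at 5.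

**Step 3.** The hindered nitronate may couple on oxygen or at the allenyl terminus, or on the wrong face. The fallback sets out from 5 and uses a π-allylpalladium electrophile. Methyl (2E)-3-(trimethylsilyl)prop-2-en-1-yl carbonate F7 (from the commercial alcohol and methyl chloroformate) and Pd(PPh3)4 give the E vinylsilane nitro compound F8, with attack at the allyl terminus remote from silicon. Zinc reduction gives the amine F9, and condensation with 10 gives the imine F10. Acid cyclization of F10 loses silicon and rejoins the route at 12. The E silyl group is equatorial in the favoured chair, so this variant should be slower and less secure at C5.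

**Steps 9 and 10.** The 2,2,6-trisubstituted piperidine nitrogen may add too slowly, or the adduct may revert by retro-Michael reaction before the olefination. The fallback sets out from 13 and closes ring C by metathesis. N-Alkylation with methyl 2-(bromomethyl)prop-2-enoate (K2CO3, MeCN) gives the N-allyl amino alcohol F11. Parikh–Doering oxidation gives the aldehyde F12, and Takai–Lombardo methylenation (Zn, CH2Br2, TiCl4) gives the diene F13. Ring-closing metathesis of its ammonium salt with the second-generation Grubbs catalyst RuCl2(=CHPh)(PCy3)(H2IMes) rejoins the route at 17.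

**Step 16.** Facial selectivity may be poor if the tertiary amine of 20 binds zinc, and the acetylide may attack C19 with loss of chloride. The fallback sets out from 20 and 23 and sets C17 by reduction. Uncatalysed addition of the methylzinc acetylide gives the C17 epimer mixture F14, and MnO2 oxidation gives the ynone F15. Asymmetric transfer hydrogenation with RuCl(p-cymene)[(S,S)-TsDPEN] or its antipode in iPrOH rejoins the route at 24.

**Step 19.** Acylation of the C17 hydroxyl or oligomerisation may compete with closure of the 15-membered ring. The fallback sets out from 25 and blocks C17. TBSOTf and 2,6-lutidine give the C17 silyl ether F16, and LiOH gives the silylated seco acid F17. The same lactonization gives the silylated macrolactone F18, and HF·pyridine rejoins the route at 27.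

## Further compounds

F1 | step 7 | tert-butyl{(2R)-2-[(1R,2S)-2-nitro-2-(prop-2-en-1-yl)cyclopentyl]propoxy}diphenylsilane | CC(C)(C)[Si](c1ccccc1)(c1ccccc1)OC[C@H](C)[C@H]1CCC[C@@]1(CC=C)[N+](=O)[O-]
F2 | step 7 | methyl (2Z)-6-{(1S,2R)-2-[(2R)-1-{[tert-butyl(diphenyl)silyl]oxy}propan-2-yl]-1-nitrocyclopentyl}hex-2-enoate | CC(C)(C)[Si](c1ccccc1)(c1ccccc1)OC[C@H](C)[C@H]1CCC[C@@]1(CCC/C=C\C(=O)OC)[N+](=O)[O-]
F3 | step 7 | methyl 2-[(1R,5S,7R)-1-[(2R)-1-{[tert-butyl(diphenyl)silyl]oxy}propan-2-yl]-6-azaspiro[4.5]decan-7-yl]acetate | CC(C)(C)[Si](c1ccccc1)(c1ccccc1)OC[C@H](C)[C@H]1CCC[C@]12CCC[C@H](CC(=O)OC)N2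
F4 | step 1 | (1E)-5-chloro-1-nitropent-1-ene | [O-][N+](=O)/C=C/CCCCl
F5 | step 1 | (2R,3R)-6-chloro-2-methyl-3-(nitromethyl)hexan-1-ol | OC[C@H](C)[C@@H](CCCCl)C[N+](=O)[O-]
F6 | step 1 | tert-butyl{[(2R,3R)-6-chloro-2-methyl-3-(nitromethyl)hexyl]oxy}diphenylsilane | CC(C)(C)[Si](c1ccccc1)(c1ccccc1)OC[C@H](C)[C@@H](CCCCl)C[N+](=O)[O-]
F7 | step 3 | methyl (2E)-3-(trimethylsilyl)prop-2-en-1-yl carbonate | COC(=O)OC/C=C/[Si](C)(C)C
F8 | step 3 | tert-butyl{(2R)-2-[(1R,2S)-2-nitro-2-[(2E)-3-(trimethylsilyl)prop-2-en-1-yl]cyclopentyl]propoxy}diphenylsilane | CC(C)(C)[Si](c1ccccc1)(c1ccccc1)OC[C@H](C)[C@H]1CCC[C@@]1(C/C=C/[Si](C)(C)C)[N+](=O)[O-]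
F9 | step 3 | (1S,2R)-2-[(2R)-1-{[tert-butyl(diphenyl)silyl]oxy}propan-2-yl]-1-[(2E)-3-(trimethylsilyl)prop-2-en-1-yl]cyclopentan-1-amine | CC(C)(C)[Si](c1ccccc1)(c1ccccc1)OC[C@H](C)[C@H]1CCC[C@]1(N)C/C=C/[Si](C)(C)C
F10 | step 3 | (1E)-3-(benzyloxy)-N-{(1S,2R)-2-[(2R)-1-{[tert-butyl(diphenyl)silyl]oxy}propan-2-yl]-1-[(2E)-3-(trimethylsilyl)prop-2-en-1-yl]cyclopentyl}propan-1-imine | CC(C)(C)[Si](c1ccccc1)(c1ccccc1)OC[C@H](C)[C@H]1CCC[C@]1(/N=C/CCOCc1ccccc1)C/C=C/[Si](C)(C)C
F11 | step 9 | methyl 2-{[(1R,5S,7R)-1-[(2R)-1-{[tert-butyl(diphenyl)silyl]oxy}propan-2-yl]-7-(2-hydroxyethyl)-6-azaspiro[4.5]decan-6-yl]methyl}prop-2-enoate | CC(C)(C)[Si](c1ccccc1)(c1ccccc1)OC[C@H](C)[C@H]1CCC[C@]12CCC[C@H](CCO)N2CC(=C)C(=O)OC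
F12 | step 9 | methyl 2-{[(1R,5S,7R)-1-[(2R)-1-{[tert-butyl(diphenyl)silyl]oxy}propan-2-yl]-7-(2-oxoethyl)-6-azaspiro[4.5]decan-6-yl]methyl}prop-2-enoate | CC(C)(C)[Si](c1ccccc1)(c1ccccc1)OC[C@H](C)[C@H]1CCC[C@]12CCC[C@H](CC=O)N2CC(=C)C(=O)OC
F13 | step 9 | methyl 2-{[(1R,5S,7R)-1-[(2R)-1-{[tert-butyl(diphenyl)silyl]oxy}propan-2-yl]-7-(prop-2-en-1-yl)-6-azaspiro[4.5]decan-6-yl]methyl}prop-2-enoate | CC(C)(C)[Si](c1ccccc1)(c1ccccc1)OC[C@H](C)[C@H]1CCC[C@]12CCC[C@H](CC=C)N2CC(=C)C(=O)OC
F14 | step 16 | 24 as a mixture of both C17 epimers | COC(=O)C1=CC[C@H]2CCC[C@]3(CCC[C@@H]3[C@@H](C)C#CC(O)/C=C(/Cl)CCOC(C)=O)N2C1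
F15 | step 16 | methyl (1S,2R,9a'R)-2-[(2R,6E)-9-(acetyloxy)-7-chloro-5-oxonon-6-en-3-yn-2-yl]-1',4',7',8',9',9a'-hexahydrospiro[cyclopentane-1,6'-quinolizine]-3'-carboxylate | COC(=O)C1=CC[C@H]2CCC[C@]3(CCC[C@@H]3[C@@H](C)C#CC(=O)/C=C(/Cl)CCOC(C)=O)N2C1
F16 | step 19 | C17 tert-butyldimethylsilyl ether of 25 | COC(=O)C1=CC[C@H]2CCC[C@]3(CCC[C@@H]3[C@@H](C)/C=C\[C@@H](O[Si](C)(C)C(C)(C)C)/C=C(/Cl)CCOC(C)=O)N2C1
F17 | step 19 | C17 tert-butyldimethylsilyl ether of 26 | OC(=O)C1=CC[C@H]2CCC[C@]3(CCC[C@@H]3[C@@H](C)/C=C\[C@@H](O[Si](C)(C)C(C)(C)C)/C=C(/Cl)CCO)N2C1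
F18 | step 19 | C17 tert-butyldimethylsilyl ether of 27 | C[C@H]1/C=C\[C@@H](O[Si](C)(C)C(C)(C)C)/C=C(/Cl)CCOC(=O)C2=CC[C@H]3CCC[C@]4(CCC[C@H]14)N3C2
A1 | alternative 1 | dimethyl (2E,9E)-6-nitroundeca-2,9-dienedioate | COC(=O)/C=C/CCCC(CCC/C=C/C(=O)OC)[N+](=O)[O-]
A2 | alternative 1 | methyl (E)-6-[2-(2-methoxy-2-oxoethyl)-1-nitrocyclopentyl]hex-2-enoate, single enantiomer as drawn | COC(=O)C[C@H]1CCC[C@@]1(CCC/C=C/C(=O)OC)[N+](=O)[O-]
A3 | alternative 2 | C2 enol triflate of the tricyclic core carrying the C17 silyl ether side chain and a free C21 hydroxyl | FC(F)(F)S(=O)(=O)OC1=CC[C@H]2CCC[C@]3(CCC[C@@H]3[C@@H](C)/C=C\[C@@H](O[Si](C)(C)C(C)(C)C)/C=C(/Cl)CCO)N2C1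
A4 | alternative 2 | C17 tert-butyldimethylsilyl ether of the target | C[C@H]1/C=C\[C@@H](O[Si](C)(C)C(C)(C)C)/C=C(/Cl)CCOC(=O)C2=CC[C@H]3CCC[C@]4(CCC[C@H]14)N3C2
A5 | alternative 3 | methyl (4E)-8-{(1S,2R)-1-amino-2-[(2R)-1-{[tert-butyl(dimethyl)silyl]oxy}propan-2-yl]cyclopentyl}-3-oxooct-4-enoate | CC(C)(C)[Si](C)(C)OC[C@H](C)[C@H]1CCC[C@]1(N)CCC/C=C/C(=O)CC(=O)OC
A6 | alternative 3 | tricyclic β-keto ester (spiro-fused methyl 2-oxoquinolizidine-3-carboxylate) | CC(C)(C)[Si](C)(C)OC[C@H](C)[C@H]1CCC[C@]12CCC[C@@H]3CC(=O)C(C(=O)OC)CN23
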